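## Retrosynthetic overview

1. The target is lutein 5,6-epoxide dipalmitate. The last disconnection is the C12–C13 single bond of the undecaene, giving a C16 trienyl pinacolboronate (ring A, the epoxidised cyclohexane, with the C3 palmitate) and a C24 methyl-capped pentaenyne (ring B, the cyclohexene, with the C3' palmitate). They are joined by a rhodium-catalysed syn-hydroalkenylation of the alkyne.
2. Enabling feature: C13 carries the C20 methyl group and sits in the E,E-diene C11=C12–C13(CH3)=C14 with H-14 cis to C12. This diene is therefore the syn C12–H adduct of a C13≡C14 triple bond whose only other substituent is that methyl. Rings A and B, with all five stereocentres, are attached at C6 and C6', far from the reacting atoms.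
3. Boronate half: C11=C12 by boron–Wittig olefination, C7–C11 by Horner–Wadsworth–Emmons reaction on the ring A epoxy aldehyde, the C5/C6 oxirane by Sharpless epoxidation of an allylic alcohol made from (4R,6R)-actinol through its enol triflate.
4. Alkyne half: C15=C15' by Horner–Wadsworth–Emmons reaction with a but-2-ynylphosphonate, C9'–C15' by two nitrile olefination/reduction cycles, the C3' hydroxyl by allylic oxidation and asymmetric transfer hydrogenation of (R)-α-ionone.
5. Ring order: no carbocycle is built (ring A comes from actinol, ring B from α-ionone); the only ring closed is the oxirane on ring A (step 5).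

Key step: step 23

Assumption: (4R,6R)-actinol and (R)-α-ionone are bought as single enantiomers, and minor olefin isomers from the olefination steps are removed by chromatography or crystallisation before the next step.

## Route

Step 1
Reactants: 1 (4R,6R)-4-hydroxy-2,2,6-trimethylcyclohexan-1-one
Product: 2 (4R,6R)-4-(tert-butyldimethylsilyloxy)-2,2,6-trimethylcyclohexan-1-one
Conditions: TBSCl, imidazole, DMF, rt
Reagents that add atoms: tert-butyldimethylsilyl chloride, CC(C)(C)[Si](C)(C)Cl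
Why: Imidazole-promoted silylation masks the secondary alcohol for the enolate, hydride and oxidation steps ahead without touching either stereocentre (silyl ether protection).

Step 2
Reactants: 2 silyl ether ketone
Product: 4 (4R)-4-(tert-butyldimethylsilyloxy)-2,6,6-trimethylcyclohex-1-en-1-yl trifluoromethanesulfonate, via lithium enolate 3 (not isolated)
Conditions: LiN(i-Pr)2, THF, −78 °C; PhNTf2, −78 to 0 °C
Reagents that add atoms: N-phenylbis(trifluoromethanesulfonimide), O=S(=O)(N(c1ccccc1)S(=O)(=O)C(F)(F)F)C(F)(F)F; lithium diisopropylamide, [Li+].CC(C)[N-]C(C)C (lithium in 3 only)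
Why: Deprotonation is possible only at C6 because C2 is quaternary, so enolate formation and O-sulfonylation give a single enol triflate and deliberately erase the C6 methyl stereocentre (enol triflate synthesis).

Step 3
Reactants: 4 enol triflate
Product: 5 methyl (4R)-4-(tert-butyldimethylsilyloxy)-2,6,6-trimethylcyclohex-1-ene-1-carboxylate
Conditions: Pd(OAc)2 (5 mol %), PPh3, Et3N, CO (1 atm), MeOH/DMF, 60 °C
Reagents that add atoms: carbon monoxide, [C-]#[O+]; methanol, CO
Why: Oxidative addition of the enol triflate to zerovalent palladium, CO insertion and methanolysis of the acyl-palladium species give the conjugated ester (palladium-catalysed alkoxycarbonylation).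

Step 4
Reactants: 5 unsaturated ester
Product: 6 [(4R)-4-(tert-butyldimethylsilyloxy)-2,6,6-trimethylcyclohex-1-en-1-yl]methanol
Conditions: i-Bu2AlH, CH2Cl2, −78 to 0 °C; aq. potassium sodium tartrate
Reagents that add atoms: none
Why: Two hydride transfers from i-Bu2AlH reduce the unsaturated ester to the allylic alcohol without conjugate reduction (ester 1,2-reduction).

Step 5
Reactants: 6 allylic alcohol
Product: 7 [(1R,4S,6R)-4-(tert-butyldimethylsilyloxy)-2,2,6-trimethyl-7-oxabicyclo[4.1.0]heptan-1-yl]methanol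
Conditions: Ti(Oi-Pr)4 (20 mol %), D-(−)-diethyl tartrate (25 mol %), t-BuOOH, 4 Å molecular sieves, CH2Cl2, −20 °C
Reagents that add atoms: tert-butyl hydroperoxide, CC(C)(C)OO
Why: In this Sharpless asymmetric epoxidation the D-(−)-tartrate ligand should deliver the peroxide oxygen to the olefin face anti to the C4 silyloxy group, which is also the sterically favoured face, so both oxirane carbons (carotenoid C5 and C6) are set as 5R,6S relative to the existing carbinol centre.

Step 6
Reactants: 7 epoxy alcohol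
Product: 8 (1S,4S,6R)-4-(tert-butyldimethylsilyloxy)-2,2,6-trimethyl-7-oxabicyclo[4.1.0]heptane-1-carbaldehyde
Conditions: Pr4N[RuO4] (5 mol %), N-methylmorpholine N-oxide, 4 Å molecular sieves, CH2Cl2, rt
Reagents that add atoms: none
Why: The neutral Ley–Griffith oxidation converts the neopentyl-type primary alcohol into a non-enolisable aldehyde and leaves the acid-sensitive epoxide and the silyl ether alone.

Step 7
Reactants: 8 epoxy aldehyde; 9 diethyl (3-cyano-2-methylprop-2-en-1-yl)phosphonate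
Product: 10 (2E,4E)-5-[(1S,4S,6R)-4-(tert-butyldimethylsilyloxy)-2,2,6-trimethyl-7-oxabicyclo[4.1.0]heptan-1-yl]-3-methylpenta-2,4-dienenitrile
Conditions: NaH, THF, 0 °C to rt
Reagents that add atoms: none
Why: Horner–Wadsworth–Emmons olefination with the nitrile-stabilised allylic phosphonate anion should form C7=C8 E-selectively, while equilibration of the allyl anion favours the 9E geometry of the trisubstituted olefin.

Step 8
Reactants: 10 dienenitrile
Product: 12 (2E,4E)-5-[(1S,4S,6R)-4-(tert-butyldimethylsilyloxy)-2,2,6-trimethyl-7-oxabicyclo[4.1.0]heptan-1-yl]-3-methylpenta-2,4-dienal, via N-aluminio aldimine 11 (not isolated)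
Conditions: i-Bu2AlH, CH2Cl2, −78 °C; aq. NaH2PO4/Na2HPO4 (pH 7), 0 °C
Reagents that add atoms: diisobutylaluminium hydride, CC(C)C[AlH]CC(C)C (aluminium in 11 only); water, O
Why: A single hydride transfer stops at the N-aluminio aldimine, and buffered hydrolysis converts it into the dienal without acid that would rearrange the vinyl epoxide (nitrile half-reduction).

Step 9
Reactants: 12 silyl ether dienal
Product: 13 (2E,4E)-5-[(1S,4S,6R)-4-hydroxy-2,2,6-trimethyl-7-oxabicyclo[4.1.0]heptan-1-yl]-3-methylpenta-2,4-dienal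
Conditions: Bu4NF, THF, 0 °C to rt
Reagents that add atoms: none
Why: Fluoride cleaves the Si–O bond under nearly neutral conditions that the epoxide and the dienal tolerate (desilylation).

Step 10
Reactants: 13 hydroxy dienal; 14 hexadecanoyl chloride
Product: 15 (2E,4E)-5-[(1S,4S,6R)-4-(hexadecanoyloxy)-2,2,6-trimethyl-7-oxabicyclo[4.1.0]heptan-1-yl]-3-methylpenta-2,4-dienal
Conditions: pyridine, DMAP (cat.), CH2Cl2, 0 °C to rt
Reagents that add atoms: none
Why: DMAP-catalysed acylation of the secondary alcohol by the acid chloride proceeds with retention at C3 and installs the first palmitate (esterification).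

Step 11
Reactants: 15 palmitate dienal; 16 bis(4,4,5,5-tetramethyl-1,3,2-dioxaborolan-2-yl)methane
Product: 18 2-[(1E,3E,5E)-6-[(1S,4S,6R)-4-(hexadecanoyloxy)-2,2,6-trimethyl-7-oxabicyclo[4.1.0]heptan-1-yl]-4-methylhexa-1,3,5-trien-1-yl]-4,4,5,5-tetramethyl-1,3,2-dioxaborolane, via lithiated bis(boronate) 17 (not isolated)
Conditions: lithium 2,2,6,6-tetramethylpiperidide, 16, THF, 0 °C; 15, −78 °C to rt
Reagents that add atoms: lithium 2,2,6,6-tetramethylpiperidide, [Li+].CC1(C)CCCC(C)(C)[N-]1 (lithium in 17 only)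
Why: In this boron–Wittig olefination the lithiated geminal bis(boronate) adds to the aldehyde and syn-elimination of lithium pinacolborate should give the E-alkenylboronate, the stabilised carbanion being expected to leave the palmitate and the epoxide alone.

Step 12
Reactants: 19 (3E)-4-[(1R)-2,6,6-trimethylcyclohex-2-en-1-yl]but-3-en-2-one
Product: 20 2-methyl-2-[(E)-2-[(1R)-2,6,6-trimethylcyclohex-2-en-1-yl]ethenyl]-1,3-dioxolane
Conditions: HOCH2CH2OH, HC(OMe)3, p-TsOH (cat.), rt
Reagents that add atoms: ethylene glycol, OCCO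
Why: Acid-catalysed ketalisation with the orthoformate as water scavenger masks the side-chain enone carbonyl, so the ring ketone introduced next is the only reducible carbonyl (dioxolane formation).

Step 13
Reactants: 20 dioxolane
Product: 21 (4R)-3,5,5-trimethyl-4-[(E)-2-(2-methyl-1,3-dioxolan-2-yl)ethenyl]cyclohex-2-en-1-one
Conditions: Rh2(cap)4 [dirhodium tetrakis(caprolactamate)] (1 mol %), t-BuOOH (aq.), K2CO3, CH2Cl2, rt
Reagents that add atoms: tert-butyl hydroperoxide, CC(C)(C)OO
Why: Allylic C–H oxidation by tert-butylperoxyl radicals attacks the accessible ring allylic methylene (carotenoid C3'), as is known for α-ionone-type rings, and gives the ring enone without touching the C6' stereocentre (allylic oxidation).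

Step 14
Reactants: 21 ring enone
Product: 22 (1R,4R)-3,5,5-trimethyl-4-[(E)-2-(2-methyl-1,3-dioxolan-2-yl)ethenyl]cyclohex-2-en-1-ol
Conditions: RuCl[(R,R)-TsDPEN](p-cymene) (2 mol %), HCO2Na, H2O/EtOAc, 40 °C
Reagents that add atoms: none
Why: In this Noyori–Ikariya asymmetric transfer hydrogenation the (R,R)-ligand, with the alkenyl group taking the role that an aryl group plays in aryl ketones, should deliver hydride to the carbonyl face that gives the (R)-carbinol trans to the side chain, and the fully substituted β-carbon disfavours conjugate reduction.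

Step 15
Reactants: 22 hydroxy dioxolane
Product: 23 (3E)-4-[(1R,4R)-4-hydroxy-2,6,6-trimethylcyclohex-2-en-1-yl]but-3-en-2-one
Conditions: pyridinium p-toluenesulfonate (cat.), THF/H2O, rt
Reagents that add atoms: water, O
Why: Mild acid hydrolysis of the allylic dioxolane restores the methyl enone without ionising the ring allylic alcohol (ketal cleavage).

Step 16
Reactants: 23 hydroxy enone; 24 diethyl (cyanomethyl)phosphonate
Product: 25 (2E,4E)-5-[(1R,4R)-4-hydroxy-2,6,6-trimethylcyclohex-2-en-1-yl]-3-methylpenta-2,4-dienenitrile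
Conditions: NaH (not more than 24), THF, 0 °C to rt
Reagents that add atoms: none
Why: Horner–Wadsworth–Emmons olefination of the methyl ketone should give mainly the 9'E nitrile, and with no more base than phosphonate the hydroxyl stays protonated and the C6' hydrogen is not removed.

Step 17
Reactants: 25 hydroxy dienenitrile
Product: 27 (2E,4E)-5-[(1R,4R)-4-hydroxy-2,6,6-trimethylcyclohex-2-en-1-yl]-3-methylpenta-2,4-dienal, via N-aluminio aldimine 26 (not isolated)
Conditions: i-Bu2AlH (3 equiv), CH2Cl2, −78 °C; wet silica gel, 0 °C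
Reagents that add atoms: diisobutylaluminium hydride, CC(C)C[AlH]CC(C)C (aluminium in 26 only); water, O
Why: i-Bu2AlH first ties up the hydroxyl as its aluminate and then reduces the nitrile to the aldimine, which wet silica hydrolyses to the dienal (nitrile half-reduction).

Step 18
Reactants: 27 hydroxy dienal; 9 diethyl (3-cyano-2-methylprop-2-en-1-yl)phosphonate
Product: 28 (2E,4E,6E,8E)-9-[(1R,4R)-4-hydroxy-2,6,6-trimethylcyclohex-2-en-1-yl]-3,7-dimethylnona-2,4,6,8-tetraenenitrile
Conditions: NaH (not more than 9), THF, 0 °C to rt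
Reagents that add atoms: none
Why: Horner–Wadsworth–Emmons olefination with phosphonate 9 adds C12'–C15' and should form C11'=C12' E-selectively with the 13'E isomer predominant.

Step 19
Reactants: 28 hydroxy tetraenenitrile
Product: 30 (2E,4E,6E,8E)-9-[(1R,4R)-4-hydroxy-2,6,6-trimethylcyclohex-2-en-1-yl]-3,7-dimethylnona-2,4,6,8-tetraenal, via N-aluminio aldimine 29 (not isolated)
Conditions: i-Bu2AlH (3 equiv), CH2Cl2, −78 °C; wet silica gel, 0 °C
Reagents that add atoms: diisobutylaluminium hydride, CC(C)C[AlH]CC(C)C (aluminium in 29 only); water, O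
Why: The same nitrile half-reduction as in step 17 gives the tetraenal of the C20 stage.

Step 20
Reactants: 30 hydroxy tetraenal; 14 hexadecanoyl chloride
Product: 31 (1R,4R)-4-[(1E,3E,5E,7E)-3,7-dimethyl-9-oxonona-1,3,5,7-tetraen-1-yl]-3,5,5-trimethylcyclohex-2-en-1-yl hexadecanoate
Conditions: pyridine, DMAP (cat.), CH2Cl2, 0 °C to rt
Reagents that add atoms: none
Why: DMAP-catalysed acylation installs the second palmitate with retention at C3' now that all hydride steps on this half are over (esterification).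

Step 21
Reactants: 32 1-bromobut-2-yne
Product: 33 diethyl but-2-yn-1-ylphosphonate
Conditions: P(OEt)3, neat, 120 °C
Reagents that add atoms: triethyl phosphite, CCOP(OCC)OCC
Why: In this Michaelis–Arbuzov reaction SN2 attack of the phosphite on the propargylic bromide and dealkylation by bromide give the phosphonate.

Step 22
Reactants: 31 palmitate tetraenal; 33 diethyl but-2-yn-1-ylphosphonate
Product: 34 (1R,4R)-4-[(1E,3E,5E,7E,9E)-3,7-dimethyltrideca-1,3,5,7,9-pentaen-11-yn-1-yl]-3,5,5-trimethylcyclohex-2-en-1-yl hexadecanoate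
Conditions: NaN(SiMe3)2, THF, −78 to 0 °C
Reagents that add atoms: none
Why: Horner–Wadsworth–Emmons olefination with the propargylic phosphonate anion should form C15=C15' E-selectively and place the methyl-capped C13≡C14 alkyne at the chain end, the aldehyde reacting far faster than the ester at low temperature.

Step 23
Reactants: 18 trienyl pinacolboronate (1.3 equiv); 34 methyl-capped pentaenyne
Product: 35 (3S,5R,6S,3'R,6'R)-5,6-epoxy-5,6-dihydro-β,ε-carotene-3,3'-diyl dihexadecanoate
Conditions: [Rh(OH)(cod)]2 (3 mol %), K3PO4 (20 mol %), toluene/1,4-dioxane/H2O (10:10:1), 40 °C, argon, exclusion of light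
Reagents that add atoms: none
Why: Proposed new method: transmetalation of 18 to the hydroxo-rhodium catalyst gives a trienyl complex of monovalent rhodium that adds syn across the C13≡C14 triple bond of 34, carbon to the methyl-capped C13 and rhodium to C14, and protonolysis of the C14–Rh bond by water releases 35 and regenerates Rh–OH, so the C12–C13 bond and the trisubstituted 13E olefin are made together and the undecaene is completed in the final operation. The closest known reaction type is the rhodium-catalysed syn-hydroarylation and hydroalkenylation of internal alkynes with organoboron reagents, which on 1-aryl-1-propynes delivers the organic group to the methyl-bearing carbon; its use on a methyl-capped polyenyne with a polyenylboronate has not been shown. No ring is closed and no stereocentre is formed; the one new stereo-element, the C13=C14 geometry, is fixed by the suprafacial delivery of C12 and hydrogen (H-14 cis to C12, hence C12 trans to C15). The step needs regioselectivity for C13 over C14, which the small methyl cap at C13 and the conjugative stabilisation of rhodium at C14 next to the C15=C15' olefin should secure. It also needs chemoselectivity for the single alkyne over nine C=C bonds, two esters and the vinyl epoxide, which the much faster insertion of alkynes into the Rh–C bond and the neutral aqueous medium should secure. The five ring stereocentres are remote and untouched.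

## Compound list

1 | (4R,6R)-4-hydroxy-2,2,6-trimethylcyclohexan-1-one ((4R,6R)-actinol) | O[C@H]1CC(C)(C)C(=O)[C@H](C)C1 | starting material
2 | (4R,6R)-4-{[tert-butyl(dimethyl)silyl]oxy}-2,2,6-trimethylcyclohexan-1-one | CC(C)(C)[Si](C)(C)O[C@H]1CC(C)(C)C(=O)[C@H](C)C1 | intermediate
3 | lithium (4R)-4-{[tert-butyl(dimethyl)silyl]oxy}-2,6,6-trimethylcyclohex-1-en-1-olate | [Li+].CC(C)(C)[Si](C)(C)O[C@H]1CC(C)(C)C([O-])=C(C)C1 | intermediate
4 | (4R)-4-{[tert-butyl(dimethyl)silyl]oxy}-2,6,6-trimethylcyclohex-1-en-1-yl trifluoromethanesulfonate | CC(C)(C)[Si](C)(C)O[C@H]1CC(C)(C)C(OS(=O)(=O)C(F)(F)F)=C(C)C1 | intermediate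
5 | methyl (4R)-4-{[tert-butyl(dimethyl)silyl]oxy}-2,6,6-trimethylcyclohex-1-ene-1-carboxylate | CC(C)(C)[Si](C)(C)O[C@H]1CC(C)(C)C(C(=O)OC)=C(C)C1 | intermediate
6 | [(4R)-4-{[tert-butyl(dimethyl)silyl]oxy}-2,6,6-trimethylcyclohex-1-en-1-yl]methanol | CC(C)(C)[Si](C)(C)O[C@H]1CC(C)(C)C(CO)=C(C)C1 | intermediate
7 | [(1R,4S,6R)-4-{[tert-butyl(dimethyl)silyl]oxy}-2,2,6-trimethyl-7-oxabicyclo[4.1.0]heptan-1-yl]methanol | CC(C)(C)[Si](C)(C)O[C@H]1CC(C)(C)[C@]2(CO)O[C@]2(C)C1 | intermediate
8 | (1S,4S,6R)-4-{[tert-butyl(dimethyl)silyl]oxy}-2,2,6-trimethyl-7-oxabicyclo[4.1.0]heptane-1-carbaldehyde | CC(C)(C)[Si](C)(C)O[C@H]1CC(C)(C)[C@]2(C=O)O[C@]2(C)C1 | intermediate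
9 | diethyl (3-cyano-2-methylprop-2-en-1-yl)phosphonate (E/Z mixture) | CCOP(=O)(CC(C)=CC#N)OCC | starting material
10 | (2E,4E)-5-[(1S,4S,6R)-4-{[tert-butyl(dimethyl)silyl]oxy}-2,2,6-trimethyl-7-oxabicyclo[4.1.0]heptan-1-yl]-3-methylpenta-2,4-dienenitrile | CC(C)(C)[Si](C)(C)O[C@H]1CC(C)(C)[C@]2(/C=C/C(C)=C/C#N)O[C@]2(C)C1 | intermediate
11 | N-(diisobutylalumanyl)imine of aldehyde 12 | CC(C)(C)[Si](C)(C)O[C@H]1CC(C)(C)[C@]2(/C=C/C(C)=C/C=N[Al](CC(C)C)CC(C)C)O[C@]2(C)C1 | intermediate
12 | (2E,4E)-5-[(1S,4S,6R)-4-{[tert-butyl(dimethyl)silyl]oxy}-2,2,6-trimethyl-7-oxabicyclo[4.1.0]heptan-1-yl]-3-methylpenta-2,4-dienal | CC(C)(C)[Si](C)(C)O[C@H]1CC(C)(C)[C@]2(/C=C/C(C)=C/C=O)O[C@]2(C)C1 | intermediate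
13 | (2E,4E)-5-[(1S,4S,6R)-4-hydroxy-2,2,6-trimethyl-7-oxabicyclo[4.1.0]heptan-1-yl]-3-methylpenta-2,4-dienal | O[C@H]1CC(C)(C)[C@]2(/C=C/C(C)=C/C=O)O[C@]2(C)C1 | intermediate
14 | hexadecanoyl chloride (palmitoyl chloride) | CCCCCCCCCCCCCCCC(=O)Cl | starting material
15 | (2E,4E)-5-[(1S,4S,6R)-4-(hexadecanoyloxy)-2,2,6-trimethyl-7-oxabicyclo[4.1.0]heptan-1-yl]-3-methylpenta-2,4-dienal | CCCCCCCCCCCCCCCC(=O)O[C@H]1CC(C)(C)[C@]2(/C=C/C(C)=C/C=O)O[C@]2(C)C1 | intermediate
16 | bis(4,4,5,5-tetramethyl-1,3,2-dioxaborolan-2-yl)methane | C(B1OC(C)(C)C(C)(C)O1)B1OC(C)(C)C(C)(C)O1 | starting material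
17 | lithium bis(4,4,5,5-tetramethyl-1,3,2-dioxaborolan-2-yl)methanide | [Li+].[CH-](B1OC(C)(C)C(C)(C)O1)B1OC(C)(C)C(C)(C)O1 | intermediate
18 | 2-[(1E,3E,5E)-6-[(1S,4S,6R)-4-(hexadecanoyloxy)-2,2,6-trimethyl-7-oxabicyclo[4.1.0]heptan-1-yl]-4-methylhexa-1,3,5-trien-1-yl]-4,4,5,5-tetramethyl-1,3,2-dioxaborolane | CCCCCCCCCCCCCCCC(=O)O[C@H]1CC(C)(C)[C@]2(/C=C/C(C)=C/C=C/B3OC(C)(C)C(C)(C)O3)O[C@]2(C)C1 | intermediate
19 | (3E)-4-[(1R)-2,6,6-trimethylcyclohex-2-en-1-yl]but-3-en-2-one ((R)-α-ionone) | CC(=O)/C=C/[C@H]1C(C)=CCCC1(C)C | starting material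
20 | 2-methyl-2-[(E)-2-[(1R)-2,6,6-trimethylcyclohex-2-en-1-yl]ethenyl]-1,3-dioxolane | CC1(/C=C/[C@H]2C(C)=CCCC2(C)C)OCCO1 | intermediate
21 | (4R)-3,5,5-trimethyl-4-[(E)-2-(2-methyl-1,3-dioxolan-2-yl)ethenyl]cyclohex-2-en-1-one | CC1(/C=C/[C@H]2C(C)=CC(=O)CC2(C)C)OCCO1 | intermediate
22 | (1R,4R)-3,5,5-trimethyl-4-[(E)-2-(2-methyl-1,3-dioxolan-2-yl)ethenyl]cyclohex-2-en-1-ol | CC1(/C=C/[C@H]2C(C)=C[C@H](O)CC2(C)C)OCCO1 | intermediate
23 | (3E)-4-[(1R,4R)-4-hydroxy-2,6,6-trimethylcyclohex-2-en-1-yl]but-3-en-2-one ((3R,6R)-3-hydroxy-α-ionone) | CC(=O)/C=C/[C@H]1C(C)=C[C@H](O)CC1(C)C | intermediate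
24 | diethyl (cyanomethyl)phosphonate | CCOP(=O)(CC#N)OCC | starting material
25 | (2E,4E)-5-[(1R,4R)-4-hydroxy-2,6,6-trimethylcyclohex-2-en-1-yl]-3-methylpenta-2,4-dienenitrile | N#C/C=C(C)/C=C/[C@H]1C(C)=C[C@H](O)CC1(C)C | intermediate
26 | O,N-bis(diisobutylalumanyl) derivative of the aldimine of 27 | CC(C)C[Al](CC(C)C)N=C/C=C(C)/C=C/[C@H]1C(C)=C[C@H](O[Al](CC(C)C)CC(C)C)CC1(C)C | intermediate
27 | (2E,4E)-5-[(1R,4R)-4-hydroxy-2,6,6-trimethylcyclohex-2-en-1-yl]-3-methylpenta-2,4-dienal | O=C/C=C(C)/C=C/[C@H]1C(C)=C[C@H](O)CC1(C)C | intermediate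
28 | (2E,4E,6E,8E)-9-[(1R,4R)-4-hydroxy-2,6,6-trimethylcyclohex-2-en-1-yl]-3,7-dimethylnona-2,4,6,8-tetraenenitrile | N#C/C=C(C)/C=C/C=C(C)/C=C/[C@H]1C(C)=C[C@H](O)CC1(C)C | intermediate
29 | O,N-bis(diisobutylalumanyl) derivative of the aldimine of 30 | CC(C)C[Al](CC(C)C)N=C/C=C(C)/C=C/C=C(C)/C=C/[C@H]1C(C)=C[C@H](O[Al](CC(C)C)CC(C)C)CC1(C)C | intermediate
30 | (2E,4E,6E,8E)-9-[(1R,4R)-4-hydroxy-2,6,6-trimethylcyclohex-2-en-1-yl]-3,7-dimethylnona-2,4,6,8-tetraenal | O=C/C=C(C)/C=C/C=C(C)/C=C/[C@H]1C(C)=C[C@H](O)CC1(C)C | intermediate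
31 | (1R,4R)-4-[(1E,3E,5E,7E)-3,7-dimethyl-9-oxonona-1,3,5,7-tetraen-1-yl]-3,5,5-trimethylcyclohex-2-en-1-yl hexadecanoate | O=C/C=C(C)/C=C/C=C(C)/C=C/[C@H]1C(C)=C[C@H](OC(=O)CCCCCCCCCCCCCCC)CC1(C)C | intermediate
32 | 1-bromobut-2-yne | CC#CCBr | starting material
33 | diethyl but-2-yn-1-ylphosphonate | CCOP(=O)(CC#CC)OCC | intermediate
34 | (1R,4R)-4-[(1E,3E,5E,7E,9E)-3,7-dimethyltrideca-1,3,5,7,9-pentaen-11-yn-1-yl]-3,5,5-trimethylcyclohex-2-en-1-yl hexadecanoate | CC#C/C=C/C=C(C)/C=C/C=C(C)/C=C/[C@H]1C(C)=C[C@H](OC(=O)CCCCCCCCCCCCCCC)CC1(C)C | intermediate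
35 | (3S,5R,6S,3'R,6'R)-5,6-epoxy-5,6-dihydro-β,ε-carotene-3,3'-diyl dihexadecanoate (lutein 5,6-epoxide dipalmitate) | CCCCCCCCCCCCCCCC(=O)O[C@H]1CC(C)(C)[C@]2(/C=C/C(C)=C/C=C/C(C)=C/C=C/C=C(C)/C=C/C=C(C)/C=C/[C@H]3C(C)=C[C@H](OC(=O)CCCCCCCCCCCCCCC)CC3(C)C)O[C@]2(C)C1 | target

## Step count and risks

Total step count: 23.
Longest linear sequence: 12 steps (steps 1 to 11, then step 23).

Steps most likely to fail:

1. Step 23 (the step proposed as a new method). What may go wrong: insertion of the alkyne with the opposite regiochemistry, protodeboronation of 18 outrunning carbometalation, or loss of the C13=C14 geometry by isomerisation of the dienyl-rhodium intermediate. The fallback uses known chemistry, a Suzuki–Miyaura coupling of a preformed C13 iodide. (2E)-3-Iodobut-2-en-1-ol is converted with PBr3 into (2E)-1-bromo-3-iodobut-2-ene F1. A Michaelis–Arbuzov reaction with triethyl phosphite then gives diethyl [(2E)-3-iodobut-2-en-1-yl]phosphonate F2. Horner–Wadsworth–Emmons olefination of aldehyde 31 with this phosphonate (NaN(SiMe3)2, THF, −78 °C) should give the all-E hexaenyl iodide (1R,4R)-4-[(1E,3E,5E,7E,9E,11E)-12-iodo-3,7-dimethyltrideca-1,3,5,7,9,11-hexaen-1-yl]-3,5,5-trimethylcyclohex-2-en-1-yl hexadecanoate F3. This iodide is coupled with boronate 18 [Pd(PPh3)4, aqueous K3PO4, THF, rt], which forms the same C12–C13 bond with retention of both olefin geometries. The fallback sets out from 31 and 18 and comes back to the route at 35.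

2. Step 14. What may go wrong: poor facial selectivity of hydride transfer if the preference of the catalyst is opposed by the ring, or competing reduction of the enone C=C bond. The fallback replaces catalyst control by substrate-controlled reduction plus stereoinversion. Luche reduction of 21 (NaBH4, CeCl3·7H2O, MeOH, −40 °C) should give 22 together with its carbinol epimer (1S,4R)-3,5,5-trimethyl-4-[(E)-2-(2-methyl-1,3-dioxolan-2-yl)ethenyl]cyclohex-2-en-1-ol F4, separable on silica. The epimer is inverted by a Mitsunobu reaction (4-nitrobenzoic acid, PPh3, diisopropyl azodicarboxylate, THF, 0 °C) to (1R,4R)-3,5,5-trimethyl-4-[(E)-2-(2-methyl-1,3-dioxolan-2-yl)ethenyl]cyclohex-2-en-1-yl 4-nitrobenzoate F5, and methanolysis (K2CO3, MeOH) releases 22. The fallback sets out from 21 and comes back to the route at 22.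

3. Step 11. What may go wrong: deprotonation of the palmitate α-position or attack on the ester by the lithiated bis(boronate), or incomplete E-selectivity in the boron–oxygen elimination. The fallback replaces carbonyl olefination by alkyne hydroboration. Silyl ether aldehyde 12 is homologated with dimethyl (1-diazo-2-oxopropyl)phosphonate (K2CO3, MeOH; Seyferth–Gilbert homologation with the Ohira–Bestmann reagent) to (1S,4S,6R)-4-{[tert-butyl(dimethyl)silyl]oxy}-2,2,6-trimethyl-1-[(1E,3E)-3-methylhexa-1,3-dien-5-yn-1-yl]-7-oxabicyclo[4.1.0]heptane F6. Desilylation with Bu4NF gives (1S,4S,6R)-2,2,6-trimethyl-1-[(1E,3E)-3-methylhexa-1,3-dien-5-yn-1-yl]-7-oxabicyclo[4.1.0]heptan-4-ol F7. Acylation with 14 (pyridine, DMAP) gives (1S,4S,6R)-2,2,6-trimethyl-1-[(1E,3E)-3-methylhexa-1,3-dien-5-yn-1-yl]-7-oxabicyclo[4.1.0]heptan-4-yl hexadecanoate F8. Hydroboration of this terminal alkyne with pinacolborane (Cp2Zr(H)Cl 5 mol %, Et3N cat., CH2Cl2, rt) is a syn, anti-Markovnikov addition and should give 18. The fallback sets out from 12 and comes back to the route at 18.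

Further compounds
F1 | step 23 | (2E)-1-bromo-3-iodobut-2-ene | BrC/C=C(C)/I
F2 | step 23 | diethyl [(2E)-3-iodobut-2-en-1-yl]phosphonate | CCOP(=O)(C/C=C(C)/I)OCC
F3 | step 23 | (1R,4R)-4-[(1E,3E,5E,7E,9E,11E)-12-iodo-3,7-dimethyltrideca-1,3,5,7,9,11-hexaen-1-yl]-3,5,5-trimethylcyclohex-2-en-1-yl hexadecanoate | I/C(C)=C/C=C/C=C(C)/C=C/C=C(C)/C=C/[C@H]1C(C)=C[C@H](OC(=O)CCCCCCCCCCCCCCC)CC1(C)C
F4 | step 14 | (1S,4R)-3,5,5-trimethyl-4-[(E)-2-(2-methyl-1,3-dioxolan-2-yl)ethenyl]cyclohex-2-en-1-ol | CC1(/C=C/[C@H]2C(C)=C[C@@H](O)CC2(C)C)OCCO1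
F5 | step 14 | (1R,4R)-3,5,5-trimethyl-4-[(E)-2-(2-methyl-1,3-dioxolan-2-yl)ethenyl]cyclohex-2-en-1-yl 4-nitrobenzoate | CC1(/C=C/[C@H]2C(C)=C[C@H](OC(=O)c3ccc(cc3)[N+](=O)[O-])CC2(C)C)OCCO1
F6 | step 11 | (1S,4S,6R)-4-{[tert-butyl(dimethyl)silyl]oxy}-2,2,6-trimethyl-1-[(1E,3E)-3-methylhexa-1,3-dien-5-yn-1-yl]-7-oxabicyclo[4.1.0]heptane | CC(C)(C)[Si](C)(C)O[C@H]1CC(C)(C)[C@]2(/C=C/C(C)=C/C#C)O[C@]2(C)C1
F7 | step 11 | (1S,4S,6R)-2,2,6-trimethyl-1-[(1E,3E)-3-methylhexa-1,3-dien-5-yn-1-yl]-7-oxabicyclo[4.1.0]heptan-4-ol | O[C@H]1CC(C)(C)[C@]2(/C=C/C(C)=C/C#C)O[C@]2(C)C1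
F8 | step 11 | (1S,4S,6R)-2,2,6-trimethyl-1-[(1E,3E)-3-methylhexa-1,3-dien-5-yn-1-yl]-7-oxabicyclo[4.1.0]heptan-4-yl hexadecanoate | CCCCCCCCCCCCCCCC(=O)O[C@H]1CC(C)(C)[C@]2(/C=C/C(C)=C/C#C)O[C@]2(C)C1
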